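**Retrosynthetic overview**
1. In chromone numbering (O1, C2, C3, C4, C4a, C5–C8, C8a) the carbocycle C4a–C5–C6–C7–C8–C8a is read as D-glucose: C8, C7, C6 are sugar C4, C3, C2 (bought), C8a is sugar C5, C5 is sugar C1 and C4a is sugar C6.
2. Key disconnection C4a–C5: a Ferrier carbocyclisation of a glucose hex-5-enopyranoside turns the pyranose into the cyclohexanone (carbocycle closed first) and sets the C5 hydroxyl cis to the C6 oxygen under control of the three bought centres.
3. The pyrone ring is closed second: C4–C4a and O1–C8a form together by [4+2] addition of an acylketene (O1, C2, C3, C4 and the arylethyl chain) to the C8a=C4a silyl enol ether, followed by loss of silanol.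
4. The acylketene comes from a dioxinone made by γ-benzylation of the diketene–acetone adduct; one global debenzylation ends the route.

Key step: step 3

Remark: the target SMILES is read as (5S,6S,7R,8S), with 5-OH/6-OH cis, 6-OH/7-OH trans and 7-OH/8-OH trans, which is the D-gluco pattern at C6–C8. Compounds 1, 10 and 12 are assumed to be commercial.

**Step 1**
Reactants: 1 methyl α-D-glucopyranoside
Product: 2 methyl 6-deoxy-6-iodo-α-D-glucopyranoside
Conditions: PPh3, I2, imidazole, THF, reflux
Reagents that add atoms: iodine, II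
Why: Garegg–Samuelsson (Appel-type) iodination; the alkoxyphosphonium ion forms selectively at the unhindered primary 6-OH and is displaced by iodide, so the secondary hydroxyls and all stereocentres stay untouched.

**Step 2**
Reactants: 2 methyl 6-deoxy-6-iodo-α-D-glucopyranoside
Product: 4 methyl 2,3,4-tri-O-benzyl-6-deoxy-α-D-xylo-hex-5-enopyranoside, via tribenzyl iodide 3 (not isolated)
Conditions: NaH (excess), BnBr, DMF, 0 °C → rt
Reagents that add atoms: benzyl bromide, BrCc1ccccc1
Why: Williamson benzylation of the three alkoxides followed in the same pot by E2 dehydroiodination of the primary iodide by the excess hydride should give the exocyclic enol ether; fast O-benzylation in the presence of benzyl bromide should keep O-3 from closing onto C6 as a 3,6-anhydro ring.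

**Step 3**
Reactants: 4 methyl 2,3,4-tri-O-benzyl-6-deoxy-α-D-xylo-hex-5-enopyranoside
Product: 6 (2S,3R,4S,5S)-2,3,4-tris(benzyloxy)-5-hydroxycyclohexan-1-one, via mercurio ketoaldehyde 5 (not isolated)
Conditions: Hg(OCOCF3)2 (10 mol %), acetone–H2O (2:1), rt
Reagents that add atoms: water, O
Why: Ferrier carbocyclisation: Hg(II) adds with water across the exocyclic enol ether C5=C6, the C5 hemiketal collapses with loss of methanol to the acyclic 6-mercurio-5-keto aldehyde 5, and this mercury enolate adds to the C1 aldehyde, which frees Hg(II) for the next turnover. The closest known reaction type is this same catalytic mercury(II) carbocyclisation of 2,3,4-tri-O-benzyl-hex-5-enopyranosides to 2-deoxyinososes. The one ring formed, the carbocycle C4a–C5–C6–C7–C8–C8a of the target, closes by a 6-(enolexo)-exo-trig intramolecular aldol addition that makes the C4a–C5 bond (sugar C6–C1). The only new stereocentre, C5 of the target, is controlled by the three benzyloxy-bearing centres: in the chair-like transition state they sit equatorial and the aldehyde oxygen sits axial, bridged through mercury to the enolate oxygen, so the new hydroxyl should end up axial, trans to sugar O-3 and cis to sugar O-2, which is the required (5S) 5,6-cis relationship. The step needs this diastereoselectivity and no β-elimination of the new hydroxyl; the chelated chair should secure the first and the neutral aqueous acetone at room temperature the second.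

**Step 4**
Reactants: 6 (2S,3R,4S,5S)-2,3,4-tris(benzyloxy)-5-hydroxycyclohexan-1-one
Product: 7 (2S,3R,4R,5S)-2,3,4-tris(benzyloxy)-5-(triethylsilyloxy)cyclohexan-1-one (same geometry as 6; the C4 descriptor changes only by CIP priority)
Conditions: TESOTf, 2,6-lutidine, CH2Cl2, –78 °C
Reagents that add atoms: triethylsilyl trifluoromethanesulfonate, CC[Si](CC)(CC)OS(=O)(=O)C(F)(F)F
Why: O-silylation with a silyl triflate and a hindered pyridine base is fast at –78 °C and not basic enough to trigger β-elimination or to epimerise the α-benzyloxy centre; no stereocentre is touched.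

**Step 5**
Reactants: 7 (2S,3R,4R,5S)-2,3,4-tris(benzyloxy)-5-(triethylsilyloxy)cyclohexan-1-one
Product: 9 trimethylsilyl enol ether of 7 on the methylene side [4,5,6-tris(benzyloxy)-3-(triethylsilyloxy)-1-(trimethylsilyloxy)cyclohex-1-ene with the four stereocentres as in 7], via lithium enolate 8 (not isolated)
Conditions: TMSCl, LDA, THF, –78 °C (in situ quench); non-aqueous work-up, used crude
Reagents that add atoms: chlorotrimethylsilane, C[Si](C)(C)Cl
Why: Kinetic enolisation with LDA in the presence of TMSCl should remove a proton from the unsubstituted C6 methylene rather than the hindered tertiary α-benzyloxy C2–H (whose deprotonation would place a donor oxygen on the enolate carbon), and immediate O-silylation at –78 °C should keep the enolate from expelling the β-silyloxy group, so C2 (future C8) is not epimerised.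

**Step 6**
Reactants: 10 3-benzyloxy-4-methoxybenzyl alcohol
Product: 11 3-benzyloxy-4-methoxybenzyl bromide
Conditions: PBr3, CH2Cl2, 0 °C; used without storage
Reagents that add atoms: phosphorus tribromide, BrP(Br)Br
Why: Bromination of an electron-rich benzylic alcohol through its bromophosphite (nucleophilic substitution by bromide); the aryl benzyl and methyl ethers are stable at 0 °C.

**Step 7**
Reactants: 12 2,2,6-trimethyl-4H-1,3-dioxin-4-one; 11 3-benzyloxy-4-methoxybenzyl bromide
Product: 14 6-[2-(3-benzyloxy-4-methoxyphenyl)ethyl]-2,2-dimethyl-4H-1,3-dioxin-4-one, via lithium dienolate 13 (not isolated)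
Conditions: LDA, THF–DMPU, –78 °C; then 11, –78 → –20 °C
Reagents that add atoms: none
Why: Vinylogous (γ-selective) alkylation of the lithium dienolate of the dioxinone with a reactive benzylic bromide in the presence of DMPU, a known way to extend the 6-methyl group of this acylketene precursor.

**Step 8**
Reactants: 9 trimethylsilyl enol ether of 7; 14 6-[2-(3-benzyloxy-4-methoxyphenyl)ethyl]-2,2-dimethyl-4H-1,3-dioxin-4-one
Product: 18 (5S,6S,7R,8S)-6,7,8-tris(benzyloxy)-2-[2-(3-benzyloxy-4-methoxyphenyl)ethyl]-5-hydroxy-5,6,7,8-tetrahydro-4H-chromen-4-one, via acylketene 15 (not isolated), via silyl ketal cycloadduct 16 (not isolated), via triethylsilyl pyrone 17 (not isolated)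
Conditions: PhMe, 110 °C, 14 (2.5 equiv) added slowly; then TFA, CH2Cl2–H2O, 0 °C → rt
Reagents that add atoms: none
Why: Thermal retro-[4+2] of the dioxinone gives acylketene 15, which should be trapped by the silyl enol ether in a hetero-Diels–Alder reaction of an α-oxoketene with an enol ether (nucleophilic C4a attacks the ketene carbon, the acyl oxygen closes on C8a); acid then eliminates trimethylsilanol to aromatise to the γ-pyrone and cleaves the triethylsilyl ether, the two transient centres C4a and C8a are erased and C5–C8 are not involved.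

**Step 9**
Reactants: 18 (5S,6S,7R,8S)-6,7,8-tris(benzyloxy)-2-[2-(3-benzyloxy-4-methoxyphenyl)ethyl]-5-hydroxy-5,6,7,8-tetrahydro-4H-chromen-4-one
Product: 19 (5S,6S,7R,8S)-5,6,7,8-tetrahydroxy-2-[2-(3-hydroxy-4-methoxyphenyl)ethyl]-5,6,7,8-tetrahydro-4H-chromen-4-one (CNP0224308.1)
Conditions: BCl3, C6HMe5, CH2Cl2, –78 °C; then MeOH
Reagents that add atoms: none
Why: Lewis acid debenzylation with BCl3 and pentamethylbenzene as a non-basic benzyl cation scavenger should cleave the four O–CH2Ph bonds without hydrogen, so the pyrone C2=C3 bond is not reduced; boron bound to the pyrone carbonyl disfavours ionisation at C5 and C8, so the four stereocentres should be retained, and the aryl methyl ether is stable at this temperature.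

**Compound list**
1 | methyl α-D-glucopyranoside | CO[C@@H]1[C@H](O)[C@@H](O)[C@H](O)[C@@H](CO)O1 | starting material
2 | methyl 6-deoxy-6-iodo-α-D-glucopyranoside | CO[C@@H]1[C@H](O)[C@@H](O)[C@H](O)[C@@H](CI)O1 | intermediate
3 | tribenzyl iodide: methyl 2,3,4-tri-O-benzyl-6-deoxy-6-iodo-α-D-glucopyranoside (formed in the flask in step 2) | CO[C@@H]1[C@H](OCc2ccccc2)[C@@H](OCc2ccccc2)[C@H](OCc2ccccc2)[C@@H](CI)O1 | intermediate
4 | methyl 2,3,4-tri-O-benzyl-6-deoxy-α-D-xylo-hex-5-enopyranoside | CO[C@@H]1[C@H](OCc2ccccc2)[C@@H](OCc2ccccc2)[C@H](OCc2ccccc2)C(=C)O1 | intermediate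
5 | mercurio ketoaldehyde: 2,3,4-tri-O-benzyl-6-deoxy-6-(trifluoroacetoxymercurio)-D-xylo-hexos-5-ulose (formed in the flask in step 3) | O=C[C@H](OCc1ccccc1)[C@@H](OCc1ccccc1)[C@H](OCc1ccccc1)C(=O)C[Hg]OC(=O)C(F)(F)F | intermediate
6 | (2S,3R,4S,5S)-2,3,4-tris(benzyloxy)-5-hydroxycyclohexan-1-one | O=C1[C@@H](OCc2ccccc2)[C@H](OCc2ccccc2)[C@@H](OCc2ccccc2)[C@@H](O)C1 | intermediate
7 | (2S,3R,4R,5S)-2,3,4-tris(benzyloxy)-5-(triethylsilyloxy)cyclohexan-1-one | O=C1[C@@H](OCc2ccccc2)[C@H](OCc2ccccc2)[C@@H](OCc2ccccc2)[C@@H](O[Si](CC)(CC)CC)C1 | intermediate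
8 | lithium enolate of 7 on the methylene side (formed in the flask in step 5) | [Li]OC1=C[C@H](O[Si](CC)(CC)CC)[C@H](OCc2ccccc2)[C@@H](OCc2ccccc2)[C@@H]1OCc1ccccc1 | intermediate
9 | trimethylsilyl enol ether of 7: 4,5,6-tris(benzyloxy)-3-(triethylsilyloxy)-1-(trimethylsilyloxy)cyclohex-1-ene, stereocentres as in 7 | C[Si](C)(C)OC1=C[C@H](O[Si](CC)(CC)CC)[C@H](OCc2ccccc2)[C@@H](OCc2ccccc2)[C@@H]1OCc1ccccc1 | intermediate
10 | 3-benzyloxy-4-methoxybenzyl alcohol | COc1ccc(CO)cc1OCc1ccccc1 | starting material
11 | 3-benzyloxy-4-methoxybenzyl bromide | COc1ccc(CBr)cc1OCc1ccccc1 | intermediate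
12 | 2,2,6-trimethyl-4H-1,3-dioxin-4-one | CC1=CC(=O)OC(C)(C)O1 | starting material
13 | lithium dienolate of 12 (formed in the flask in step 7) | C=C1C=C(O[Li])OC(C)(C)O1 | intermediate
14 | 6-[2-(3-benzyloxy-4-methoxyphenyl)ethyl]-2,2-dimethyl-4H-1,3-dioxin-4-one | COc1ccc(CCC2=CC(=O)OC(C)(C)O2)cc1OCc1ccccc1 | intermediate
15 | acylketene: 5-(3-benzyloxy-4-methoxyphenyl)-3-oxopent-1-en-1-one (formed in the flask in step 8) | COc1ccc(CCC(=O)C=C=O)cc1OCc1ccccc1 | intermediate
16 | silyl ketal cycloadduct: cis-fused 6,7,8-tris(benzyloxy)-2-[2-(3-benzyloxy-4-methoxyphenyl)ethyl]-5-(triethylsilyloxy)-8a-(trimethylsilyloxy)-4a,5,6,7,8,8a-hexahydro-4H-chromen-4-one, drawn as the isomer from addition anti to the C5 and C8 oxygens; C4a and C8a are transient (formed in the flask in step 8) | COc1ccc(CCC2=CC(=O)[C@H]3[C@H](O[Si](CC)(CC)CC)[C@H](OCc4ccccc4)[C@@H](OCc4ccccc4)[C@H](OCc4ccccc4)[C@@]3(O[Si](C)(C)C)O2)cc1OCc1ccccc1 | intermediate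
17 | triethylsilyl pyrone: 5-O-triethylsilyl ether of 18 (formed in the flask in step 8) | COc1ccc(CCc2cc(=O)c3c(o2)[C@@H](OCc4ccccc4)[C@H](OCc4ccccc4)[C@@H](OCc4ccccc4)[C@H]3O[Si](CC)(CC)CC)cc1OCc1ccccc1 | intermediate
18 | (5S,6S,7R,8S)-6,7,8-tris(benzyloxy)-2-[2-(3-benzyloxy-4-methoxyphenyl)ethyl]-5-hydroxy-5,6,7,8-tetrahydro-4H-chromen-4-one | COc1ccc(CCc2cc(=O)c3c(o2)[C@@H](OCc4ccccc4)[C@H](OCc4ccccc4)[C@@H](OCc4ccccc4)[C@H]3O)cc1OCc1ccccc1 | intermediate
19 | (5S,6S,7R,8S)-5,6,7,8-tetrahydroxy-2-[2-(3-hydroxy-4-methoxyphenyl)ethyl]-5,6,7,8-tetrahydro-4H-chromen-4-one | COc1ccc(CCc2cc(=O)c3c(o2)[C@@H](O)[C@H](O)[C@@H](O)[C@H]3O)cc1O | target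

**Step count**
Total: 9 steps. Longest linear sequence: 7 steps (steps 1, 2, 3, 4, 5, 8, 9).

**Steps most likely to fail**

Step 8. The acylketene may dimerise or be consumed faster than the hindered, inductively deactivated silyl enol ether traps it, or the β-silyloxy group may be lost from the ketal intermediate before aromatisation. The fallback builds the pyrone by aldol addition, oxidation and cycloisomerisation; it sets out from ketone 7 and bromide 11 and comes back to the route at pyrone 17. Bromide 11 and propargylmagnesium bromide should give 4-(3-benzyloxy-4-methoxyphenyl)but-1-yne F1. Lithiation of F1 (n-BuLi, THF, –78 °C) and formylation with DMF should give 5-(3-benzyloxy-4-methoxyphenyl)pent-2-ynal F2. The lithium enolate 8, made from 7 with LDA at –78 °C, should add to F2 in an aldol reaction to give the propargylic aldol adduct F3 as a mixture at the two new centres. Dess–Martin oxidation should give the 2-alkynoyl-1,3-diketone F4, which loses both new centres on enolisation. Gold(I)- or acid-catalysed 6-endo-dig addition of the enol oxygen to the ynone should close the pyrone to 17, which is desilylated to 18 as in step 8.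

Step 5. Deprotonation may occur on the benzyloxy side, with loss of regiocontrol and epimerisation of the future C8, or the enolate may eliminate the β-silyloxy group. The fallback replaces kinetic deprotonation by thermodynamic regiocontrol in an enamine; it sets out from ketone 7 and comes back at pyrone 17. Ketone 7 with morpholine and TiCl4 in toluene at 0 °C should give the less substituted morpholine enamine F5, because allylic 1,3-strain keeps the double bond away from the benzyloxy-bearing carbon and no strong base is present. F5 is a stronger nucleophile than the silyl enol ether; heated with 14 in toluene it should trap acylketene 15, and acid treatment of the adduct should expel morpholine to give 17 and then 18.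

Step 7. Competing α-alkylation and dialkylation of the dienolate, or low conversion, may occur. The fallback assembles the same carbon chain by terminal alkylation of an acetoacetate dianion; it sets out from bromide 11 and comes back at dioxinone 14. The dianion of tert-butyl acetoacetate (NaH, then n-BuLi, THF, 0 °C) should be alkylated at its terminal carbon by 11 to give tert-butyl 5-(3-benzyloxy-4-methoxyphenyl)-3-oxopentanoate F6. Acetone, trifluoroacetic anhydride and TFA should convert F6 into dioxinone 14.

**Further compounds**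
F1 | step 8 | 4-(3-benzyloxy-4-methoxyphenyl)but-1-yne | COc1ccc(CCC#C)cc1OCc1ccccc1
F2 | step 8 | 5-(3-benzyloxy-4-methoxyphenyl)pent-2-ynal | COc1ccc(CCC#CC=O)cc1OCc1ccccc1
F3 | step 8 | aldol adduct: 2,3,4-tris(benzyloxy)-6-[5-(3-benzyloxy-4-methoxyphenyl)-1-hydroxypent-2-yn-1-yl]-5-(triethylsilyloxy)cyclohexan-1-one, C2–C5 as in 7, mixture at C6 and the carbinol carbon | O=C1[C@@H](OCc2ccccc2)[C@H](OCc2ccccc2)[C@@H](OCc2ccccc2)[C@@H](O[Si](CC)(CC)CC)C1C(O)C#CCCc1ccc(OC)c(OCc2ccccc2)c1
F4 | step 8 | 2,3,4-tris(benzyloxy)-6-[5-(3-benzyloxy-4-methoxyphenyl)pent-2-ynoyl]-5-(triethylsilyloxy)cyclohexan-1-one, C2–C5 as in 7, C6 enolisable | O=C1[C@@H](OCc2ccccc2)[C@H](OCc2ccccc2)[C@@H](OCc2ccccc2)[C@@H](O[Si](CC)(CC)CC)C1C(=O)C#CCCc1ccc(OC)c(OCc2ccccc2)c1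
F5 | step 5 | morpholine enamine of 7 on the methylene side: 4-[4,5,6-tris(benzyloxy)-3-(triethylsilyloxy)cyclohex-1-en-1-yl]morpholine, stereocentres as in 7 | O1CCN(CC1)C1=C[C@H](O[Si](CC)(CC)CC)[C@H](OCc2ccccc2)[C@@H](OCc2ccccc2)[C@@H]1OCc1ccccc1
F6 | step 7 | tert-butyl 5-(3-benzyloxy-4-methoxyphenyl)-3-oxopentanoate | COc1ccc(CCC(=O)CC(=O)OC(C)(C)C)cc1OCc1ccccc1
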